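**Plan**

- Numbering and enabling feature: the chain runs from C1 (alkyne CH) to C15 (ethyl CH3); ring A is the oxolane O–C6–C7–C8–C9 and ring B the oxocane O–C7–C8–C9–C10–C11–C12–C13. Ring A with C10 on C9 is a 2,5-anhydro-3-deoxy-D-arabino-hexose (C10 = sugar C1, C9 = C2, C8 = C3, C7 = C4, C6 = C5, C5 = C6): C6 and C7 have the D-glucose configurations and C9 is glucose C2 inverted, so ring A can be made from a glucopyranoside by moving the ring oxygen from C1 to C2.
- Retrosynthetic cuts, in order: C1–C2 (Colvin) and C3=C4 (cross-metathesis); C4–C5 (vinyl cuprate on a C5 triflate); C10–Br and C12–Br (double SN2 on the 10,12-diol); C11=C12 (ring-closing metathesis, ring B); C10–C11 (vinyl addition to the C10 aldehyde); O–C13 (allylic etherification of the C7 hydroxyl); O–C9 of ring A (1,2-shift of the pyranose oxygen onto a C2 triflate).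
- Forward order: 3-deoxygenation and protection of a methyl α-D-glucopyranoside, 2-triflate, ring A by ring contraction, pentenyl ether on the C7 oxygen and vinyl carbinol at C10, ring B by metathesis, C12 oxygen and C10 reset, both bromides, C1–C4 enyne last.
- Stereochemistry: C6 and C7 come from D-glucose and C9 from the inversion in the key step. C13 comes from the iridium catalyst. C10 is first set by chelation-controlled addition, only to direct the epoxidation that fixes C12; it is then reset by 1,3-anti directed reduction. Both bromides arise by inversion of the diol, and the E alkene by cross-metathesis.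

Key step: step 8

Remark: methyl 4,6-O-benzylidene-α-D-glucopyranoside is taken as the commercial entry point; TBDPS = tert-butyldiphenylsilyl.
Remark: in step 11 the phosphoramidite enantiomer is the one that delivers the (3R)-pentenyl ether; its antipode would give the C13 epimer.

**Route**

Step 1
Reactants: 1 methyl 4,6-O-benzylidene-α-D-glucopyranoside
Product: 2 methyl 2-O-benzoyl-4,6-O-benzylidene-α-D-glucopyranoside
Conditions: 1-benzoylimidazole, CHCl3, reflux
Reagents that add atoms: 1-benzoylimidazole, O=C(c1ccccc1)n1ccnc1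
Why: Regioselective acyl transfer from a mild N-acylimidazole to the 2-OH, the more acidic and more reactive hydroxyl of the 2,3-diol of 4,6-O-benzylidene-α-glucosides; no stereocentre is touched.

Step 2
Reactants: 2 methyl 2-O-benzoyl-4,6-O-benzylidene-α-D-glucopyranoside
Product: 3 methyl 2-O-benzoyl-4,6-O-benzylidene-3-O-(imidazol-1-ylcarbonothioyl)-α-D-glucopyranoside
Conditions: 1,1'-thiocarbonyldiimidazole, ClCH2CH2Cl, reflux
Reagents that add atoms: 1,1'-thiocarbonyldiimidazole, S=C(n1ccnc1)n1ccnc1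
Why: Thiocarbonyl transfer to the only free hydroxyl under neutral conditions (no base, hence no benzoate migration) gives the substrate for Barton–McCombie deoxygenation.

Step 3
Reactants: 3 methyl 2-O-benzoyl-4,6-O-benzylidene-3-O-(imidazol-1-ylcarbonothioyl)-α-D-glucopyranoside
Product: 4 methyl 2-O-benzoyl-4,6-O-benzylidene-3-deoxy-α-D-ribo-hexopyranoside
Conditions: Bu3SnH, AIBN (cat.), toluene, 110 °C
Reagents that add atoms: none
Why: Barton–McCombie radical deoxygenation: the stannyl radical adds to C=S, the C3–O bond fragments and the secondary C3 radical abstracts hydrogen faster than any acyloxy shift, leaving C3 as a CH2 group.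

Step 4
Reactants: 4 methyl 2-O-benzoyl-4,6-O-benzylidene-3-deoxy-α-D-ribo-hexopyranoside
Product: 5 methyl 2-O-benzoyl-4-O-benzyl-3-deoxy-α-D-ribo-hexopyranoside
Conditions: BH3·THF, TMSOTf (cat.), CH2Cl2, 0 °C to rt
Reagents that add atoms: none
Why: Regioselective reductive opening of a 4,6-O-benzylidene acetal: the Lewis acid activates the less hindered O6 and borane reduces the oxocarbenium ion, so benzyl stays on O4 and the primary 6-OH is freed while the benzoate is inert.

Step 5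
Reactants: 5 methyl 2-O-benzoyl-4-O-benzyl-3-deoxy-α-D-ribo-hexopyranoside
Product: 6 methyl 2-O-benzoyl-4-O-benzyl-6-O-(tert-butyldiphenylsilyl)-3-deoxy-α-D-ribo-hexopyranoside
Conditions: TBDPSCl, imidazole, DMF, rt
Reagents that add atoms: tert-butyl(chloro)diphenylsilane, CC(C)(C)[Si](Cl)(c1ccccc1)c1ccccc1
Why: Standard silylation of the primary hydroxyl gives a group on the future C5 oxygen that survives every step up to the dibromide and is removed orthogonally to the benzyl ether.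

Step 6
Reactants: 6 methyl 2-O-benzoyl-4-O-benzyl-6-O-(tert-butyldiphenylsilyl)-3-deoxy-α-D-ribo-hexopyranoside
Product: 7 methyl 4-O-benzyl-6-O-(tert-butyldiphenylsilyl)-3-deoxy-α-D-ribo-hexopyranoside
Conditions: NaOMe (cat.), MeOH, rt
Reagents that add atoms: none
Why: Zemplén transesterification removes the benzoate and frees the equatorial 2-OH; the glycoside, benzyl ether and primary silyl ether are stable to catalytic methoxide.

Step 7
Reactants: 7 methyl 4-O-benzyl-6-O-(tert-butyldiphenylsilyl)-3-deoxy-α-D-ribo-hexopyranoside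
Product: 8 methyl 4-O-benzyl-6-O-(tert-butyldiphenylsilyl)-3-deoxy-2-O-(trifluoromethylsulfonyl)-α-D-ribo-hexopyranoside
Conditions: Tf2O, pyridine, CH2Cl2, −20 °C
Reagents that add atoms: trifluoromethanesulfonic anhydride, O=S(=O)(OS(=O)(=O)C(F)(F)F)C(F)(F)F
Why: Sulfonylation of the only free hydroxyl with retention gives the equatorial 2-triflate, which is isolable because the neighbouring anomeric centre retards ionisation at low temperature.

Step 8
Reactants: 8 methyl 4-O-benzyl-6-O-(tert-butyldiphenylsilyl)-3-deoxy-2-O-(trifluoromethylsulfonyl)-α-D-ribo-hexopyranoside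
Product: 10 2,5-anhydro-4-O-benzyl-6-O-(tert-butyldiphenylsilyl)-3-deoxy-D-arabino-hexose dimethyl acetal, via oxocarbenium triflate 9 (not isolated)
Conditions: MeOH, 2,6-lutidine, 65 °C
Reagents that add atoms: methanol, CO
Why: Ionisation of the equatorial C2 triflate is assisted by the ring oxygen, whose C1–O5 bond lies antiperiplanar to the C2–O bond in the chair, so O5 migrates from C1 to C2 through a three-centre transition state and leaves the methoxy-stabilised oxocarbenium ion 9, which methanol traps as the dimethyl acetal. The closest known reaction type is the solvolytic ring contraction of pyranoside 2-sulfonates (and the related deamination of 2-amino-2-deoxy sugars) to 2,5-anhydro sugars. Ring A (O, C6, C7, C8, C9) closes in a 5-exo-tet mode, O5 being tethered to sugar C2 through C5–C4–C3 while the triflate departs outside the new ring. The only new stereocentre, C9, is set by the backside (inverting) attack of O5 on sugar C2; C6 and C7 (sugar C5 and C4) are untouched, so the C10 acetal and the C7 oxygen end up cis on ring A, as ring B requires. The step needs rearrangement to win over elimination and direct substitution: an equatorial leaving group has no antiperiplanar hydrogen, the axial anomeric methoxy group opposes approach of methanol to C2, and the hindered base only takes up the triflic acid.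

Step 9
Reactants: 10 2,5-anhydro-4-O-benzyl-6-O-(tert-butyldiphenylsilyl)-3-deoxy-D-arabino-hexose dimethyl acetal
Product: 11 2,5-anhydro-6-O-(tert-butyldiphenylsilyl)-3-deoxy-D-arabino-hexose dimethyl acetal
Conditions: H2 (1 atm), 10% Pd/C, EtOAc, rt
Reagents that add atoms: none
Why: Catalytic hydrogenolysis cleaves the benzyl ether and frees the C7 hydroxyl; the silyl ether and the dimethyl acetal are inert under neutral conditions.

Step 10
Reactants: 12 (E)-pent-2-en-1-ol
Product: 13 tert-butyl (E)-pent-2-en-1-yl carbonate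
Conditions: Boc2O, DMAP (cat.), MeCN, rt
Reagents that add atoms: di-tert-butyl dicarbonate, CC(C)(C)OC(=O)OC(=O)OC(C)(C)C
Why: Acylation of the primary allylic alcohol gives the tert-butyl carbonate, whose leaving group releases only the poorly nucleophilic tert-butoxide in the next step.

Step 11
Reactants: 11 2,5-anhydro-6-O-(tert-butyldiphenylsilyl)-3-deoxy-D-arabino-hexose dimethyl acetal; 13 tert-butyl (E)-pent-2-en-1-yl carbonate
Product: 16 2,5-anhydro-6-O-(tert-butyldiphenylsilyl)-3-deoxy-4-O-[(3R)-pent-1-en-3-yl]-D-arabino-hexose dimethyl acetal, via lithium alkoxide 14 (not isolated), via copper alkoxide 15 (not isolated)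
Conditions: n-BuLi, THF, 0 °C; CuI; then 13, [Ir(cod)Cl]2 (cat.), BINOL-derived bis(1-phenylethyl)amine phosphoramidite (cat.), THF, rt
Reagents that add atoms: none
Why: Iridium-catalysed branch-selective allylic etherification of an aliphatic copper alkoxide: the alkoxide attacks the substituted terminus of the allyl–iridium intermediate anti to the metal, and the chiral phosphoramidite, not the substrate, fixes C13 as R.

Step 12
Reactants: 16 2,5-anhydro-6-O-(tert-butyldiphenylsilyl)-3-deoxy-4-O-[(3R)-pent-1-en-3-yl]-D-arabino-hexose dimethyl acetal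
Product: 17 2,5-anhydro-6-O-(tert-butyldiphenylsilyl)-3-deoxy-4-O-[(3R)-pent-1-en-3-yl]-D-arabino-hexose
Conditions: CF3CO2H/H2O, CH2Cl2, 0 °C
Reagents that add atoms: water, O
Why: Acid-catalysed acetal hydrolysis unmasks the C10 aldehyde; the short cold exposure spares the primary silyl ether and the allylic ether, and the crude aldehyde is used at once to avoid epimerisation at C9.

Step 13
Reactants: 17 2,5-anhydro-6-O-(tert-butyldiphenylsilyl)-3-deoxy-4-O-[(3R)-pent-1-en-3-yl]-D-arabino-hexose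
Product: 18 (1S)-1-[(2S,4S,5R)-5-{[(tert-butyldiphenylsilyl)oxy]methyl}-4-{[(3R)-pent-1-en-3-yl]oxy}oxolan-2-yl]prop-2-en-1-ol
Conditions: MgBr2·OEt2, CH2Cl2, −78 °C; then CH2=CHMgBr
Reagents that add atoms: vinylmagnesium bromide, C=C[Mg]Br
Why: Cram-chelate addition: magnesium held between the aldehyde oxygen and the ring A oxygen fixes the rotamer and the vinyl Grignard reagent attacks the face away from C8, which should give the 9,10-syn (10S) carbinol.

Step 14
Reactants: 18 (1S)-1-[(2S,4S,5R)-5-{[(tert-butyldiphenylsilyl)oxy]methyl}-4-{[(3R)-pent-1-en-3-yl]oxy}oxolan-2-yl]prop-2-en-1-ol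
Product: 19 (1S,3R,4Z,6S,7S,9R)-9-{[(tert-butyldiphenylsilyl)oxy]methyl}-3-ethyl-2,8-dioxabicyclo[5.2.1]dec-4-en-6-ol
Conditions: second-generation Grubbs catalyst (cat.), CH2Cl2 (high dilution), 40 °C
Reagents that add atoms: none
Why: Ring-closing metathesis of two monosubstituted allylic alkenes whose arms sit cis on ring A (C7 oxygen and C9 carbon), so ring B should close as the bridged eight-membered Z-alkene (C11=C12) with loss of ethene and without creating a stereocentre.

Step 15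
Reactants: 19 (1S,3R,4Z,6S,7S,9R)-9-{[(tert-butyldiphenylsilyl)oxy]methyl}-3-ethyl-2,8-dioxabicyclo[5.2.1]dec-4-en-6-ol
Product: 20 (1S,3R,4S,5R,6R,7S,9R)-9-{[(tert-butyldiphenylsilyl)oxy]methyl}-4,5-epoxy-3-ethyl-2,8-dioxabicyclo[5.2.1]decan-6-ol
Conditions: VO(acac)2 (cat.), t-BuOOH, CH2Cl2, 0 °C to rt
Reagents that add atoms: tert-butyl hydroperoxide, CC(C)(C)OO
Why: Hydroxyl-directed epoxidation: the vanadium alkoxide of the C10 alcohol delivers oxygen to the alkene face syn to that hydroxyl (the sense established for cyclooct-2-enols), which overrides the adjacent ethyl group and places the C12–O bond in the configuration needed for the later inversion.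

Step 16
Reactants: 20 (1S,3R,4S,5R,6R,7S,9R)-9-{[(tert-butyldiphenylsilyl)oxy]methyl}-4,5-epoxy-3-ethyl-2,8-dioxabicyclo[5.2.1]decan-6-ol
Product: 21 (1S,3R,4S,5S,7S,9R)-9-{[(tert-butyldiphenylsilyl)oxy]methyl}-4,5-epoxy-3-ethyl-2,8-dioxabicyclo[5.2.1]decan-6-one
Conditions: Dess–Martin periodinane, NaHCO3, CH2Cl2, rt
Reagents that add atoms: none
Why: Buffered Dess–Martin oxidation converts the C10 carbinol, whose directing role is over, into the ketone without opening the epoxide; C9 is a bridgehead and cannot epimerise.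

Step 17
Reactants: 21 (1S,3R,4S,5S,7S,9R)-9-{[(tert-butyldiphenylsilyl)oxy]methyl}-4,5-epoxy-3-ethyl-2,8-dioxabicyclo[5.2.1]decan-6-one
Product: 22 (1S,3R,4R,7S,9R)-9-{[(tert-butyldiphenylsilyl)oxy]methyl}-3-ethyl-4-hydroxy-2,8-dioxabicyclo[5.2.1]decan-6-one
Conditions: (PhSe)2, NaBH4, EtOH, then AcOH, 0 °C to rt
Reagents that add atoms: none
Why: Organoselenium reduction of an α,β-epoxy ketone: selenolate opens the epoxide at C11 (α to the carbonyl) and a second selenolate removes selenium, so C11 becomes CH2 while the C12–O bond and configuration are kept and the ether oxygen at C9 is not reduced.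

Step 18
Reactants: 22 (1S,3R,4R,7S,9R)-9-{[(tert-butyldiphenylsilyl)oxy]methyl}-3-ethyl-4-hydroxy-2,8-dioxabicyclo[5.2.1]decan-6-one
Product: 23 (1S,3R,4R,6R,7S,9R)-9-{[(tert-butyldiphenylsilyl)oxy]methyl}-3-ethyl-2,8-dioxabicyclo[5.2.1]decane-4,6-diol
Conditions: Me4NBH(OAc)3, MeCN/AcOH, −30 °C
Reagents that add atoms: none
Why: Evans–Saksena reduction: after exchange of acetate on boron for the C12 hydroxyl, hydride is delivered intramolecularly to the C10 carbonyl from the face of that hydroxyl, which is also the face away from the ring A oxygen, so the 1,3-anti (10R) diol should result.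

Step 19
Reactants: 23 (1S,3R,4R,6R,7S,9R)-9-{[(tert-butyldiphenylsilyl)oxy]methyl}-3-ethyl-2,8-dioxabicyclo[5.2.1]decane-4,6-diol
Product: 24 (1S,3R,4S,6S,7S,9R)-4,6-dibromo-9-{[(tert-butyldiphenylsilyl)oxy]methyl}-3-ethyl-2,8-dioxabicyclo[5.2.1]decane
Conditions: CBr4, P(n-C8H17)3, toluene, 70 °C
Reagents that add atoms: carbon tetrabromide, BrC(Br)(Br)Br
Why: Appel-type bromination, the reagent pair used for secondary alcohols next to ether carbons in medium-ring ethers: each alkoxyphosphonium ion is displaced by bromide with inversion, turning the 10R,12R diol into the 10S,12S dibromide.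

Step 20
Reactants: 24 (1S,3R,4S,6S,7S,9R)-4,6-dibromo-9-{[(tert-butyldiphenylsilyl)oxy]methyl}-3-ethyl-2,8-dioxabicyclo[5.2.1]decane
Product: 25 [(1S,3R,4S,6S,7S,9R)-4,6-dibromo-3-ethyl-2,8-dioxabicyclo[5.2.1]decan-9-yl]methanol
Conditions: HF·pyridine, THF, 0 °C to rt
Reagents that add atoms: none
Why: Fluoride-mediated desilylation under acidic, non-basic conditions frees the C5 hydroxyl without risk of E2 elimination of the secondary bromides.

Step 21
Reactants: 25 [(1S,3R,4S,6S,7S,9R)-4,6-dibromo-3-ethyl-2,8-dioxabicyclo[5.2.1]decan-9-yl]methanol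
Product: 26 [(1S,3R,4S,6S,7S,9R)-4,6-dibromo-3-ethyl-2,8-dioxabicyclo[5.2.1]decan-9-yl]methyl trifluoromethanesulfonate
Conditions: Tf2O, 2,6-lutidine, CH2Cl2, −78 °C
Reagents that add atoms: trifluoromethanesulfonic anhydride, O=S(=O)(OS(=O)(=O)C(F)(F)F)C(F)(F)F
Why: Triflation of the only hydroxyl activates the primary C5 carbon far above the hindered secondary bromides; the triflate is used crude and cold.

Step 22
Reactants: 26 [(1S,3R,4S,6S,7S,9R)-4,6-dibromo-3-ethyl-2,8-dioxabicyclo[5.2.1]decan-9-yl]methyl trifluoromethanesulfonate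
Product: 27 (1S,3R,4S,6S,7S,9R)-4,6-dibromo-3-ethyl-9-(prop-2-en-1-yl)-2,8-dioxabicyclo[5.2.1]decane
Conditions: CH2=CHMgBr, CuI (cat.), THF, −40 to 0 °C
Reagents that add atoms: vinylmagnesium bromide, C=C[Mg]Br
Why: Copper-catalysed substitution of a primary triflate by a vinyl Grignard reagent forms the C4–C5 bond at low temperature, where the ring secondary bromides (β-oxygenated and hindered) should not react.

Step 23
Reactants: 27 (1S,3R,4S,6S,7S,9R)-4,6-dibromo-3-ethyl-9-(prop-2-en-1-yl)-2,8-dioxabicyclo[5.2.1]decane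
Product: 28 (2E)-4-[(1S,3R,4S,6S,7S,9R)-4,6-dibromo-3-ethyl-2,8-dioxabicyclo[5.2.1]decan-9-yl]but-2-enal
Conditions: (E)-crotonaldehyde (excess), second-generation Hoveyda–Grubbs catalyst (cat.), CH2Cl2, 40 °C
Reagents that add atoms: (E)-but-2-enal, C/C=C/C=O
Why: Cross-metathesis of the terminal alkene with an excess of an electron-poor enal gives the conjugated aldehyde under thermodynamic control, hence the E alkene at C3=C4.

Step 24
Reactants: 28 (2E)-4-[(1S,3R,4S,6S,7S,9R)-4,6-dibromo-3-ethyl-2,8-dioxabicyclo[5.2.1]decan-9-yl]but-2-enal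
Product: 29 (1S,3R,4S,6S,7S,9R)-4,6-dibromo-3-ethyl-9-[(2E)-pent-2-en-4-yn-1-yl]-2,8-dioxabicyclo[5.2.1]decane
Conditions: Me3SiCHN2, LDA, THF, −78 °C to rt
Reagents that add atoms: (trimethylsilyl)diazomethane, C[Si](C)(C)C=[N+]=[N-]
Why: Colvin rearrangement: the lithiated silyldiazomethane adds to the aldehyde, Peterson-type elimination and loss of nitrogen are followed by a 1,2-hydride shift that gives the terminal alkyne with the E alkene intact, and the amide base is consumed before the bromide-bearing substrate is added.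

**Compound list**

1 | methyl 4,6-O-benzylidene-α-D-glucopyranoside | CO[C@H]1O[C@@H]2CO[C@@H](c3ccccc3)O[C@H]2[C@H](O)[C@H]1O | starting material
2 | methyl 2-O-benzoyl-4,6-O-benzylidene-α-D-glucopyranoside | CO[C@H]1O[C@@H]2CO[C@@H](c3ccccc3)O[C@H]2[C@H](O)[C@H]1OC(=O)c4ccccc4 | intermediate
3 | methyl 2-O-benzoyl-4,6-O-benzylidene-3-O-(imidazol-1-ylcarbonothioyl)-α-D-glucopyranoside | CO[C@H]1O[C@@H]2CO[C@@H](c3ccccc3)O[C@H]2[C@H](OC(=S)n4ccnc4)[C@H]1OC(=O)c5ccccc5 | intermediate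
4 | methyl 2-O-benzoyl-4,6-O-benzylidene-3-deoxy-α-D-ribo-hexopyranoside | CO[C@H]1O[C@@H]2CO[C@@H](c3ccccc3)O[C@H]2C[C@H]1OC(=O)c4ccccc4 | intermediate
5 | methyl 2-O-benzoyl-4-O-benzyl-3-deoxy-α-D-ribo-hexopyranoside | CO[C@H]1O[C@H](CO)[C@@H](OCc2ccccc2)C[C@H]1OC(=O)c3ccccc3 | intermediate
6 | methyl 2-O-benzoyl-4-O-benzyl-6-O-(tert-butyldiphenylsilyl)-3-deoxy-α-D-ribo-hexopyranoside | CO[C@H]1O[C@H](CO[Si](c2ccccc2)(c3ccccc3)C(C)(C)C)[C@@H](OCc4ccccc4)C[C@H]1OC(=O)c5ccccc5 | intermediate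
7 | methyl 4-O-benzyl-6-O-(tert-butyldiphenylsilyl)-3-deoxy-α-D-ribo-hexopyranoside | CO[C@H]1O[C@H](CO[Si](c2ccccc2)(c3ccccc3)C(C)(C)C)[C@@H](OCc4ccccc4)C[C@H]1O | intermediate
8 | methyl 4-O-benzyl-6-O-(tert-butyldiphenylsilyl)-3-deoxy-2-O-(trifluoromethylsulfonyl)-α-D-ribo-hexopyranoside | CO[C@H]1O[C@H](CO[Si](c2ccccc2)(c3ccccc3)C(C)(C)C)[C@@H](OCc4ccccc4)C[C@H]1OS(=O)(=O)C(F)(F)F | intermediate
9 | oxocarbenium triflate: C1 methoxycarbenium ion of 2,5-anhydro-4-O-benzyl-6-O-(tert-butyldiphenylsilyl)-3-deoxy-D-arabino-hexose, triflate counter-ion | CC(C)(C)[Si](c1ccccc1)(c2ccccc2)OC[C@H]3O[C@H](C=[O+]C)C[C@@H]3OCc4ccccc4.[O-]S(=O)(=O)C(F)(F)F | intermediate (not isolated)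
10 | 2,5-anhydro-4-O-benzyl-6-O-(tert-butyldiphenylsilyl)-3-deoxy-D-arabino-hexose dimethyl acetal | CC(C)(C)[Si](c1ccccc1)(c2ccccc2)OC[C@H]3O[C@H](C(OC)OC)C[C@@H]3OCc4ccccc4 | intermediate
11 | 2,5-anhydro-6-O-(tert-butyldiphenylsilyl)-3-deoxy-D-arabino-hexose dimethyl acetal | CC(C)(C)[Si](c1ccccc1)(c2ccccc2)OC[C@H]3O[C@H](C(OC)OC)C[C@@H]3O | intermediate
12 | (E)-pent-2-en-1-ol | CC/C=C/CO | starting material
13 | tert-butyl (E)-pent-2-en-1-yl carbonate | CC/C=C/COC(=O)OC(C)(C)C | intermediate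
14 | lithium alkoxide of 11 (lithium on the C7 oxygen) | CC(C)(C)[Si](c1ccccc1)(c2ccccc2)OC[C@H]3O[C@H](C(OC)OC)C[C@@H]3O[Li] | intermediate (not isolated)
15 | copper alkoxide of 11 (copper on the C7 oxygen) | CC(C)(C)[Si](c1ccccc1)(c2ccccc2)OC[C@H]3O[C@H](C(OC)OC)C[C@@H]3O[Cu] | intermediate (not isolated)
16 | 2,5-anhydro-6-O-(tert-butyldiphenylsilyl)-3-deoxy-4-O-[(3R)-pent-1-en-3-yl]-D-arabino-hexose dimethyl acetal | CC(C)(C)[Si](c1ccccc1)(c2ccccc2)OC[C@H]3O[C@H](C(OC)OC)C[C@@H]3O[C@H](CC)C=C | intermediate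
17 | 2,5-anhydro-6-O-(tert-butyldiphenylsilyl)-3-deoxy-4-O-[(3R)-pent-1-en-3-yl]-D-arabino-hexose | CC(C)(C)[Si](c1ccccc1)(c2ccccc2)OC[C@H]3O[C@H](C=O)C[C@@H]3O[C@H](CC)C=C | intermediate
18 | (1S)-1-[(2S,4S,5R)-5-{[(tert-butyldiphenylsilyl)oxy]methyl}-4-{[(3R)-pent-1-en-3-yl]oxy}oxolan-2-yl]prop-2-en-1-ol | CC(C)(C)[Si](c1ccccc1)(c2ccccc2)OC[C@H]3O[C@H]([C@@H](O)C=C)C[C@@H]3O[C@H](CC)C=C | intermediate
19 | (1S,3R,4Z,6S,7S,9R)-9-{[(tert-butyldiphenylsilyl)oxy]methyl}-3-ethyl-2,8-dioxabicyclo[5.2.1]dec-4-en-6-ol | CC(C)(C)[Si](c1ccccc1)(c2ccccc2)OC[C@H]3O[C@H]4C[C@@H]3O[C@H](CC)/C=C\[C@@H]4O | intermediate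
20 | (1S,3R,4S,5R,6R,7S,9R)-9-{[(tert-butyldiphenylsilyl)oxy]methyl}-4,5-epoxy-3-ethyl-2,8-dioxabicyclo[5.2.1]decan-6-ol (epoxide syn to the hydroxyl) | CC(C)(C)[Si](c1ccccc1)(c2ccccc2)OC[C@H]3O[C@H]4C[C@@H]3O[C@H](CC)[C@@H]5O[C@@H]5[C@@H]4O | intermediate
21 | (1S,3R,4S,5S,7S,9R)-9-{[(tert-butyldiphenylsilyl)oxy]methyl}-4,5-epoxy-3-ethyl-2,8-dioxabicyclo[5.2.1]decan-6-one | CC(C)(C)[Si](c1ccccc1)(c2ccccc2)OC[C@H]3O[C@H]4C[C@@H]3O[C@H](CC)[C@@H]5O[C@@H]5C4=O | intermediate
22 | (1S,3R,4R,7S,9R)-9-{[(tert-butyldiphenylsilyl)oxy]methyl}-3-ethyl-4-hydroxy-2,8-dioxabicyclo[5.2.1]decan-6-one | CC(C)(C)[Si](c1ccccc1)(c2ccccc2)OC[C@H]3O[C@H]4C[C@@H]3O[C@H](CC)[C@H](O)CC4=O | intermediate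
23 | (1S,3R,4R,6R,7S,9R)-9-{[(tert-butyldiphenylsilyl)oxy]methyl}-3-ethyl-2,8-dioxabicyclo[5.2.1]decane-4,6-diol | CC(C)(C)[Si](c1ccccc1)(c2ccccc2)OC[C@H]3O[C@H]4C[C@@H]3O[C@H](CC)[C@H](O)C[C@H]4O | intermediate
24 | (1S,3R,4S,6S,7S,9R)-4,6-dibromo-9-{[(tert-butyldiphenylsilyl)oxy]methyl}-3-ethyl-2,8-dioxabicyclo[5.2.1]decane | CC(C)(C)[Si](c1ccccc1)(c2ccccc2)OC[C@H]3O[C@H]4C[C@@H]3O[C@H](CC)[C@@H](Br)C[C@@H]4Br | intermediate
25 | [(1S,3R,4S,6S,7S,9R)-4,6-dibromo-3-ethyl-2,8-dioxabicyclo[5.2.1]decan-9-yl]methanol | OC[C@H]1O[C@H]2C[C@@H]1O[C@H](CC)[C@@H](Br)C[C@@H]2Br | intermediate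
26 | [(1S,3R,4S,6S,7S,9R)-4,6-dibromo-3-ethyl-2,8-dioxabicyclo[5.2.1]decan-9-yl]methyl trifluoromethanesulfonate | FC(F)(F)S(=O)(=O)OC[C@H]1O[C@H]2C[C@@H]1O[C@H](CC)[C@@H](Br)C[C@@H]2Br | intermediate
27 | (1S,3R,4S,6S,7S,9R)-4,6-dibromo-3-ethyl-9-(prop-2-en-1-yl)-2,8-dioxabicyclo[5.2.1]decane | C=CC[C@H]1O[C@H]2C[C@@H]1O[C@H](CC)[C@@H](Br)C[C@@H]2Br | intermediate
28 | (2E)-4-[(1S,3R,4S,6S,7S,9R)-4,6-dibromo-3-ethyl-2,8-dioxabicyclo[5.2.1]decan-9-yl]but-2-enal | O=C/C=C/C[C@H]1O[C@H]2C[C@@H]1O[C@H](CC)[C@@H](Br)C[C@@H]2Br | intermediate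
29 | (1S,3R,4S,6S,7S,9R)-4,6-dibromo-3-ethyl-9-[(2E)-pent-2-en-4-yn-1-yl]-2,8-dioxabicyclo[5.2.1]decane (chain numbering: 6R,7S,9S,10S,12S,13R) | C#C/C=C/C[C@H]1O[C@H]2C[C@@H]1O[C@H](CC)[C@@H](Br)C[C@@H]2Br | target

**Step count**

Total: 24 steps. Longest linear sequence: 23 steps (steps 1–9 and 11–24); step 10 prepares carbonate 13.

**Steps most likely to fail**

1. Step 14 (ring-closing metathesis). Intermolecular metathesis to dimers and oligomers, or ring-opening of the strained bridged alkene, may outrun closure, and ruthenium hydride species may isomerise the allylic alcohol to a ketone. Fallback: ring B is closed by C10–C11 bond formation in an irreversible chromium-mediated addition. It sets out from 16: ozonolysis of the vinyl group (O3, CH2Cl2/MeOH, −78 °C, then PPh3) should give (2R)-2-{[(2R,3S,5S)-2-{[(tert-butyldiphenylsilyl)oxy]methyl}-5-(dimethoxymethyl)oxolan-3-yl]oxy}butanal F1. Stork–Zhao olefination (Ph3P=CHI from the iodomethylphosphonium iodide and NaN(SiMe3)2, THF, −78 °C) should give the (Z)-vinyl iodide tert-butyl{[(2R,3S,5S)-5-(dimethoxymethyl)-3-{[(1Z,3R)-1-iodopent-1-en-3-yl]oxy}oxolan-2-yl]methoxy}diphenylsilane F2. Acetal hydrolysis (CF3CO2H/H2O, 0 °C) gives the iodo aldehyde (2S,4S,5R)-5-{[(tert-butyldiphenylsilyl)oxy]methyl}-4-{[(1Z,3R)-1-iodopent-1-en-3-yl]oxy}oxolane-2-carbaldehyde F3. Nozaki–Hiyama–Kishi cyclisation (CrCl2, NiCl2 cat., DMSO, high dilution) is then expected to deliver allylic alcohol 19, where the fallback rejoins the route; the C10 configuration would have to be confirmed at that point.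

2. Step 19 (double bromination). The activated alcohols may be attacked transannularly by a ring oxygen (ring B oxygen on C10, ring A oxygen on C12), leading to retention or skeletal rearrangement; E2 elimination or a stalled second substitution are also possible. Fallback: the two bromides are introduced one at a time with the other oxygen masked. It sets out from 22: silylation (Et3SiOTf, 2,6-lutidine) should give (1S,3R,4R,7S,9R)-9-{[(tert-butyldiphenylsilyl)oxy]methyl}-3-ethyl-4-(triethylsilyloxy)-2,8-dioxabicyclo[5.2.1]decan-6-one F4. Reduction with NaBH4 from the face away from the ring A oxygen gives (1S,3R,4R,6R,7S,9R)-9-{[(tert-butyldiphenylsilyl)oxy]methyl}-3-ethyl-4-(triethylsilyloxy)-2,8-dioxabicyclo[5.2.1]decan-6-ol F5. Bromination with inversion (CBr4, trioctylphosphine) gives (1S,3R,4R,6S,7S,9R)-6-bromo-9-{[(tert-butyldiphenylsilyl)oxy]methyl}-3-ethyl-4-(triethylsilyloxy)-2,8-dioxabicyclo[5.2.1]decane F6. Selective removal of the triethylsilyl group (pyridinium p-toluenesulfonate, MeOH) gives (1S,3R,4R,6S,7S,9R)-6-bromo-9-{[(tert-butyldiphenylsilyl)oxy]methyl}-3-ethyl-2,8-dioxabicyclo[5.2.1]decan-4-ol F7. A second bromination with inversion at C12 leads to dibromide 24, where the fallback rejoins the route.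

3. Step 11 (iridium-catalysed etherification). The hindered secondary copper alkoxide may react slowly, so that linear ether formation or carbonate decomposition competes, and catalyst control at C13 may be eroded in a mismatched pairing. Fallback: C13 is taken from the chiral pool and the ether bond is made by SN2 with inversion. It sets out from 11: alkylation of the sodium alkoxide with (S)-2-bromobutanoic acid (NaH, THF/DMF) should give (2R)-2-{[(2R,3S,5S)-2-{[(tert-butyldiphenylsilyl)oxy]methyl}-5-(dimethoxymethyl)oxolan-3-yl]oxy}butanoic acid F8. Coupling with N,O-dimethylhydroxylamine (carbodiimide) gives (2R)-2-{[(2R,3S,5S)-2-{[(tert-butyldiphenylsilyl)oxy]methyl}-5-(dimethoxymethyl)oxolan-3-yl]oxy}-N-methoxy-N-methylbutanamide F9. Reduction with i-Bu2AlH at −78 °C gives the aldehyde already described as F1, and Wittig methylenation (Ph3P=CH2) returns to ether 16.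

Further compounds
F1 | step 14 | (2R)-2-{[(2R,3S,5S)-2-{[(tert-butyldiphenylsilyl)oxy]methyl}-5-(dimethoxymethyl)oxolan-3-yl]oxy}butanal | CC(C)(C)[Si](c1ccccc1)(c2ccccc2)OC[C@H]3O[C@H](C(OC)OC)C[C@@H]3O[C@H](CC)C=O
F2 | step 14 | tert-butyl{[(2R,3S,5S)-5-(dimethoxymethyl)-3-{[(1Z,3R)-1-iodopent-1-en-3-yl]oxy}oxolan-2-yl]methoxy}diphenylsilane | CC(C)(C)[Si](c1ccccc1)(c2ccccc2)OC[C@H]3O[C@H](C(OC)OC)C[C@@H]3O[C@H](CC)/C=C\I
F3 | step 14 | (2S,4S,5R)-5-{[(tert-butyldiphenylsilyl)oxy]methyl}-4-{[(1Z,3R)-1-iodopent-1-en-3-yl]oxy}oxolane-2-carbaldehyde | CC(C)(C)[Si](c1ccccc1)(c2ccccc2)OC[C@H]3O[C@H](C=O)C[C@@H]3O[C@H](CC)/C=C\I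
F4 | step 19 | (1S,3R,4R,7S,9R)-9-{[(tert-butyldiphenylsilyl)oxy]methyl}-3-ethyl-4-(triethylsilyloxy)-2,8-dioxabicyclo[5.2.1]decan-6-one | CC(C)(C)[Si](c1ccccc1)(c2ccccc2)OC[C@H]3O[C@H]4C[C@@H]3O[C@H](CC)[C@H](O[Si](CC)(CC)CC)CC4=O
F5 | step 19 | (1S,3R,4R,6R,7S,9R)-9-{[(tert-butyldiphenylsilyl)oxy]methyl}-3-ethyl-4-(triethylsilyloxy)-2,8-dioxabicyclo[5.2.1]decan-6-ol | CC(C)(C)[Si](c1ccccc1)(c2ccccc2)OC[C@H]3O[C@H]4C[C@@H]3O[C@H](CC)[C@H](O[Si](CC)(CC)CC)C[C@H]4O
F6 | step 19 | (1S,3R,4R,6S,7S,9R)-6-bromo-9-{[(tert-butyldiphenylsilyl)oxy]methyl}-3-ethyl-4-(triethylsilyloxy)-2,8-dioxabicyclo[5.2.1]decane | CC(C)(C)[Si](c1ccccc1)(c2ccccc2)OC[C@H]3O[C@H]4C[C@@H]3O[C@H](CC)[C@H](O[Si](CC)(CC)CC)C[C@@H]4Br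
F7 | step 19 | (1S,3R,4R,6S,7S,9R)-6-bromo-9-{[(tert-butyldiphenylsilyl)oxy]methyl}-3-ethyl-2,8-dioxabicyclo[5.2.1]decan-4-ol | CC(C)(C)[Si](c1ccccc1)(c2ccccc2)OC[C@H]3O[C@H]4C[C@@H]3O[C@H](CC)[C@H](O)C[C@@H]4Br
F8 | step 11 | (2R)-2-{[(2R,3S,5S)-2-{[(tert-butyldiphenylsilyl)oxy]methyl}-5-(dimethoxymethyl)oxolan-3-yl]oxy}butanoic acid | CC(C)(C)[Si](c1ccccc1)(c2ccccc2)OC[C@H]3O[C@H](C(OC)OC)C[C@@H]3O[C@H](CC)C(=O)O
F9 | step 11 | (2R)-2-{[(2R,3S,5S)-2-{[(tert-butyldiphenylsilyl)oxy]methyl}-5-(dimethoxymethyl)oxolan-3-yl]oxy}-N-methoxy-N-methylbutanamide | CC(C)(C)[Si](c1ccccc1)(c2ccccc2)OC[C@H]3O[C@H](C(OC)OC)C[C@@H]3O[C@H](CC)C(=O)N(C)OC
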